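# Proposed synthesis of CNP0239474.1 by desymmetrising C–H lactonisation of a bis(4-benzyloxyphenyl)methine

## Analysis of the target

The target is a (2S)-flavan. Ring A is fused to a pyran ring (O1, C2, C3, C4, C4a, C8a), C2 carries ring B (5-hydroxy-2-methoxyphenyl), C7 carries a free hydroxyl (O7), and C6 carries a 1,3-diarylpropyl chain in which Cα bears ring C (4-hydroxyphenyl) and Cγ is bonded to ring D (4-hydroxy-2-methoxyphenyl). There are two stereocentres, C2 (S) and Cα (R). They lie six bonds apart on opposite sides of the flat ring A, so neither can steer the other and each has to be set by a reagent or catalyst. Cα is the harder one, because its two aryl groups (ring A and ring C) are both electron-rich and para-oxygenated, which leaves little for methods that tell aryl groups apart by size or electronics. The sensitive features are the four free phenols (ring A is a resorcinol, ring B a hydroquinone monoether), the benzylic C2–O1 bond, which ionises in acid and can be hydrogenolysed, and the two methyl ethers, which must stay distinct from the four hydroxyls. The difficulty lies in six oxygens in two different states on four rings, the 1,2,4,5-substitution of ring A, and two unrelated stereocentres. The strategy rests on one feature: O1 on C8a is para to C6, just as the hydroxyl of ring C is para to its point of attachment. Without O7 at C7 and the C4 branch at C4a, the two aryl groups on Cα are identical 4-oxyphenyl rings and Cα is prochiral, so introducing O7 on one ring creates the stereocentre.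

## Retrosynthetic reasoning

**27 to 26.** The four phenols are released last by cleaving four O–benzyl bonds. Benzyl is chosen because its removal by hydrogenolysis leaves the two methyl ethers alone. The forward step only has to spare the benzylic C2–O1 bond of the flavan.

**26 to 25.** The O1–C2 bond is cut. Closing the pyran at this bond lets C2 be set beforehand on an open chain as a carbinol. The forward reaction is a Mitsunobu closure with inversion, so 25 must be the (R)-carbinol and must have O1 as its only free phenol.

**25 to 24 to 23, then to 19 and 22.** The carbinol comes from ketone 24 by catalyst-controlled reduction. The C3–C4 bond is cut as an aldol condensation between aldehyde 19 and acetophenone 22, which brings in ring B together with C2 and C3. The enone 23 has to be saturated before the ketone is reduced, because an E-allylic alcohol cannot reach O1 and would ionise.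

**19 to 18.** O1 must be freed in the presence of four other benzyl ethers. The formyl group at C4a makes this possible: a Lewis acid held between the carbonyl oxygen and O1 cleaves only the ortho benzyl ether. The formyl group thus supplies C4 and also singles out O1.

**18 to 16.** The C4a–C4 bond is cut. A direct electrophilic formylation at this stage would not work, because ring D is, like ring A, a 1,3-dioxygenated ring with a free position para to one oxygen and ortho to the other. C4a is therefore marked with bromine earlier, in 10, when ring D is not yet in the molecule and ring A is the only doubly activated ring. The bromine is later exchanged for lithium (17) and formylated.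

**16 to 14, then to 10 and 12.** The bond between Cγ and ring D is cut. Cγ is at the carboxyl level after the key step, and a Weinreb amide takes up exactly one aryl nucleophile. The magnesium reagent 13 is used because it does not exchange with the ring A bromide. The carbonyl of 14 is then removed by ionic hydrogenation. This acidic step is placed before the aldehyde and the flavan exist.

**10 to 9 to 8 to 7.** Bromination, O7 benzylation and opening of lactone 7 to the Weinreb amide are taken back in turn. The opening releases O7 as the only free phenol, so it can be capped without any selectivity problem.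

**7 to 6.** This is the central disconnection: the C7–O7 bond of the lactone is cut. The forward reaction is a palladium-catalysed, carboxylate-directed C–H oxygenation under the control of a chiral amino acid ligand. It must choose one of the two enantiotopic aryl rings of the achiral acid 6. One step then sets Cα, introduces O7, distinguishes O7 from O1 and marks ring A off from ring C.

**6 to 5 to 4, then to 2 and 3, and 2 to 1.** The symmetric acid is reached by saponification, conjugate reduction that spares benzyl ethers, olefination of ketone 2 with phosphonate 3, and benzylation of 1. The methyl phosphonate is used so that the reduction in methanol gives a single ester.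

**22 to 21 to 20, and 12 to 11.** The two small arenes come from commercial phenols by alkylations that use the lower nucleophilicity of a hydrogen-bonded ortho-hydroxyl.

## Alternatives that were turned down

**Alternative 1:** Ring A and the pyran ring are cut together at C4a–C5, C7–C8, C4a–C8a and C6–C7. This leads back to the open-chain diazo enone A2, in which a vinyl diazomethyl ketone carrying the Cα side chain is tethered through C4, C3, C2 and O1 to an ethynyl ether.
- Forward step: light would trigger Wolff rearrangement of A2 to a vinylketene. The ketene adds the ynol ether, and ring opening and six-electron closure of the cyclobutenone give the phenol A1 (Danheiser benzannulation).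
- For it: the substitution pattern of ring A follows from connectivity, and O7 emerges as the only free hydroxyl. On these two points it is stronger than the chosen route, which needs a bromine marker and a chelation-controlled debenzylation.
- Against it: both stereocentres must be built beforehand into a flexible chain by two separate asymmetric steps. C2 would sit in a benzylic ethynyl ether, a group that rearranges or fragments to a ketene under mild heating. The tethered version that forms an oxygen heterocycle has no close analogy.
- Comparison: all stereochemical work moves into a long precursor. The chosen route has a four-step achiral precursor and tests its one uncertain reaction at step 5.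

**Alternative 2:** The C4–C4a bond of the flav-3-ene A3 is cut, leading to the aryl propargyl ether A4 with C2 already in place.
- Forward step: Ph3PAuNTf2 would activate the terminal alkyne, C4a would attack in a 6-endo-dig hydroarylation, and A3 would be hydrogenated and debenzylated.
- For it: the pyran ring is closed in one catalytic step, where the chosen route needs seven steps from the bromide to the flavan. On step economy for the heterocycle it is clearly stronger.
- Against it: it does nothing for Cα, which would still need its own asymmetric method. Attack can also occur at C8, which is ortho to O1 as well and activated by both oxygens. A secondary propargylic ether with an ortho-methoxyphenyl group can ionise at the Lewis acidic gold and lose the C2 configuration. The last hydrogenation must saturate C3=C4 next to an allylic, benzylic C2–O1 bond.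
- Comparison: the chosen route spends more steps on the pyran but solves the diarylmethine centre.

**Alternative 3:** Cα–Cβ and O7–Cγ are cut, leading to the C6 benzhydrol A6 of a preformed flavan and the ring D hydroxystyrene A7.
- Forward step: acid would ionise A6 to an ortho-quinone methide (C7=O, C6=Cα). Cycloaddition with A7 would give the cis-2,4-diarylchroman A5, whose O7–Cγ bond is then cleaved reductively.
- For it: ring D, Cβ and Cγ arrive in one late, convergent step, and the configuration at Cγ does not matter. It is shorter than the ketone addition and deoxygenation of the chosen route.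
- Against it: C2 is too far away to control Cα, so a chiral acid would have to impose facial selectivity on a large quinone methide. A7 polymerises readily in acid. A5 contains two 2-arylchroman C–O bonds of the same kind, O7–Cγ to be broken and O1–C2 to be kept, which differ only in the para-hydroxyl of ring D.
- Comparison: the chosen route never has to discriminate two such bonds, and it sets Cα on a small lactone whose optical purity can be checked before the valuable fragments are attached.

Key step: step 5

Assumption on the chemistry: the sense of induction of the amino acid ligand in step 5 cannot be derived with certainty from the five-membered-ring case. The route is written with whichever enantiomer of Boc-tert-leucine delivers the (4R)-lactone.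

## Route

Step 1
Reactants: 1 4,4'-dihydroxybenzophenone
Product: 2 4,4'-bis(benzyloxy)benzophenone
Conditions: BnBr (2.2 equiv), K2CO3, DMF, 60 °C
Reagents that add atoms: benzyl bromide, BrCc1ccccc1
Why: Williamson ether synthesis on two equivalent phenols; the benzyl ethers later withstand organometallic reagents and fall together at the end.

Step 2
Reactants: 2 4,4'-bis(benzyloxy)benzophenone; 3 trimethyl phosphonoacetate
Product: 4 methyl 3,3-bis[4-(benzyloxy)phenyl]prop-2-enoate
Conditions: NaH, THF, reflux
Reagents that add atoms: none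
Why: Horner–Wadsworth–Emmons olefination; the ketone is symmetric, so no alkene geometry arises, and heating should compensate for the low electrophilicity of the diaryl ketone.

Step 3
Reactants: 4 methyl 3,3-bis[4-(benzyloxy)phenyl]prop-2-enoate
Product: 5 methyl 3,3-bis[4-(benzyloxy)phenyl]propanoate
Conditions: Mg turnings, MeOH, rt
Reagents that add atoms: none
Why: Dissolving-metal conjugate reduction of a β,β-diaryl acrylate by electron transfer; benzyl aryl ethers are inert to Mg in methanol, and the methyl ester cannot be scrambled by the solvent.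

Step 4
Reactants: 5 methyl 3,3-bis[4-(benzyloxy)phenyl]propanoate
Product: 6 3,3-bis[4-(benzyloxy)phenyl]propanoic acid
Conditions: LiOH·H2O, THF/MeOH/H2O, rt; then 1 M HCl
Reagents that add atoms: lithium hydroxide, [Li+].[OH-]
Why: Ester saponification; the product is achiral and has nothing that can epimerise.

Step 5
Reactants: 6 3,3-bis[4-(benzyloxy)phenyl]propanoic acid
Product: 7 (4R)-7-(benzyloxy)-4-[4-(benzyloxy)phenyl]-3,4-dihydro-2H-chromen-2-one
Conditions: Pd(OAc)2 (10 mol %), Boc-tert-leucine (30 mol %, its enantiomer chosen for the 4R lactone), PhI(OAc)2 (1.5 equiv), KOAc (2 equiv), t-BuOH, 80 °C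
Reagents that add atoms: none
Why: Proposed new method: the carboxylate of 6 binds Pd(OAc)2 carrying the mono-N-protected amino acid, and concerted metalation–deprotonation, with the ligand amide as internal base, cleaves an ortho C–H bond of one of the two enantiotopic aryl rings to give a seven-membered palladacycle of divalent palladium. PhI(OAc)2 oxidises this to tetravalent palladium, and C–O reductive elimination joins the carboxylate oxygen to the ring carbon, forming C7–O7. The closest known reaction type is the palladium and chiral amino acid catalysed desymmetrising C–H activation and C–O cyclisation of diarylacetic acids to benzofuranones; the larger palladacycle needed here is the one known from ortho olefination of 3-arylpropanoic acids. The six-membered lactone closes by reductive elimination from the metallacycle, a contraction of the seven-membered ring by loss of the metal, not by attack of a free nucleophile. The new stereocentre at Cα is controlled by the chiral ligand alone: in the metalation transition state the non-reacting aryl ring and the Cα hydrogen occupy different quadrants around the metal, and the ligand antipode decides which ring reacts. Site selectivity is secured by the substrate, since the four C–H bonds ortho to Cα are equivalent in pairs and those ortho to the benzyloxy groups are out of reach of the carboxylate. A second oxygenation is excluded because the directing carboxyl group is used up in the lactone. The acetate-buffered, non-acidic medium is chosen to hold back direct attack of the iodine oxidant on the electron-rich rings.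

Step 6
Reactants: 7 (4R)-7-(benzyloxy)-4-[4-(benzyloxy)phenyl]-3,4-dihydro-2H-chromen-2-one
Product: 8 (3R)-3-[4-(benzyloxy)-2-hydroxyphenyl]-3-[4-(benzyloxy)phenyl]-N-methoxy-N-methylpropanamide
Conditions: Me(MeO)NH·HCl, AlMe3, CH2Cl2, 0 °C to rt; then 1 M HCl
Reagents that add atoms: N,O-dimethylhydroxylamine hydrochloride, CNOC.Cl
Why: Aminolysis of an aryl ester lactone by an aluminium amide (Weinreb amide formation); Cα carries no acidic hydrogen next to a leaving group and is not touched, and O7 is set free as the only phenol.

Step 7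
Reactants: 8 (3R)-3-[4-(benzyloxy)-2-hydroxyphenyl]-3-[4-(benzyloxy)phenyl]-N-methoxy-N-methylpropanamide
Product: 9 (3R)-3-[2,4-bis(benzyloxy)phenyl]-3-[4-(benzyloxy)phenyl]-N-methoxy-N-methylpropanamide
Conditions: BnBr, K2CO3, DMF, rt
Reagents that add atoms: benzyl bromide, BrCc1ccccc1
Why: Williamson ether synthesis on the single free phenol; at room temperature alkylation of the phenoxide should outrun its return to the lactone.

Step 8
Reactants: 9 (3R)-3-[2,4-bis(benzyloxy)phenyl]-3-[4-(benzyloxy)phenyl]-N-methoxy-N-methylpropanamide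
Product: 10 (3R)-3-[2,4-bis(benzyloxy)-5-bromophenyl]-3-[4-(benzyloxy)phenyl]-N-methoxy-N-methylpropanamide
Conditions: NBS (1.05 equiv), MeCN, 0 °C
Reagents that add atoms: N-bromosuccinimide, O=C1CCC(=O)N1Br
Why: Electrophilic aromatic bromination; ring A is the only resorcinol diether present, and C4a (para to O7, ortho to O1) is favoured over C8, which is flanked by two benzyloxy groups, and over the mono-ether ring C.

Step 9
Reactants: 11 4-bromo-3-methoxyphenol
Product: 12 4-(benzyloxy)-1-bromo-2-methoxybenzene
Conditions: BnBr, K2CO3, acetone, reflux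
Reagents that add atoms: benzyl bromide, BrCc1ccccc1
Why: Williamson ether synthesis; it gives the ring D building block with bromine at the future point of attachment.

Step 10
Reactants: 10 (3R)-3-[2,4-bis(benzyloxy)-5-bromophenyl]-3-[4-(benzyloxy)phenyl]-N-methoxy-N-methylpropanamide; 12 4-(benzyloxy)-1-bromo-2-methoxybenzene
Product: 14 (3R)-1-[4-(benzyloxy)-2-methoxyphenyl]-3-[2,4-bis(benzyloxy)-5-bromophenyl]-3-[4-(benzyloxy)phenyl]propan-1-one, via arylmagnesium bromide 13 (not isolated)
Conditions: 12, Mg turnings, I2 (cat.), THF, reflux; then 10, THF, 0 °C to rt; then 1 M HCl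
Reagents that add atoms: none
Why: Weinreb ketone synthesis; the magnesium chelate of the tetrahedral adduct stops the addition at the ketone, and an arylmagnesium halide, unlike an aryllithium, does not exchange with the ring A bromide.

Step 11
Reactants: 14 (3R)-1-[4-(benzyloxy)-2-methoxyphenyl]-3-[2,4-bis(benzyloxy)-5-bromophenyl]-3-[4-(benzyloxy)phenyl]propan-1-one
Product: 16 1,5-bis(benzyloxy)-2-bromo-4-{(1R)-3-[4-(benzyloxy)-2-methoxyphenyl]-1-[4-(benzyloxy)phenyl]propyl}benzene, via benzylic carbinol 15 (not isolated)
Conditions: Et3SiH (4 equiv), TFA/CH2Cl2 (1:4), 0 °C to rt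
Reagents that add atoms: none
Why: Ionic hydrogenation; hydride transfer to the protonated ketone gives 15, whose cation is stabilised by the ortho-methoxy and para-benzyloxy groups of ring D and takes up a second hydride, while Cα is not involved.

Step 12
Reactants: 16 1,5-bis(benzyloxy)-2-bromo-4-{(1R)-3-[4-(benzyloxy)-2-methoxyphenyl]-1-[4-(benzyloxy)phenyl]propyl}benzene
Product: 18 2,4-bis(benzyloxy)-5-{(1R)-3-[4-(benzyloxy)-2-methoxyphenyl]-1-[4-(benzyloxy)phenyl]propyl}benzaldehyde, via aryllithium 17 (not isolated)
Conditions: n-BuLi (1.1 equiv), THF, −78 °C; then DMF, −78 to 0 °C; then 1 M HCl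
Reagents that add atoms: N,N-dimethylformamide, CN(C)C=O
Why: Bromine–lithium exchange and formylation with a formamide; the bromine fixes the site at C4a, so the equally electron-rich ring D cannot compete, and at −78 °C exchange is faster than any benzylic deprotonation.

Step 13
Reactants: 18 2,4-bis(benzyloxy)-5-{(1R)-3-[4-(benzyloxy)-2-methoxyphenyl]-1-[4-(benzyloxy)phenyl]propyl}benzaldehyde
Product: 19 4-(benzyloxy)-2-hydroxy-5-{(1R)-3-[4-(benzyloxy)-2-methoxyphenyl]-1-[4-(benzyloxy)phenyl]propyl}benzaldehyde
Conditions: MgBr2·OEt2 (3 equiv), toluene/Et2O, 80 °C; then 1 M HCl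
Reagents that add atoms: none
Why: Chelation-controlled ether cleavage; magnesium bound between the formyl oxygen and O1 activates only the ortho benzyl ether toward bromide, so the other three benzyl ethers and both methyl ethers, none of which lies ortho to a carbonyl group, should remain.

Step 14
Reactants: 20 2',5'-dihydroxyacetophenone
Product: 21 1-[5-(benzyloxy)-2-hydroxyphenyl]ethan-1-one
Conditions: BnBr (1.05 equiv), K2CO3, acetone, reflux
Reagents that add atoms: benzyl bromide, BrCc1ccccc1
Why: Selective Williamson ether synthesis; the 2'-hydroxyl is tied up in a hydrogen bond to the ketone and is much less nucleophilic than the 5'-hydroxyl.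

Step 15
Reactants: 21 1-[5-(benzyloxy)-2-hydroxyphenyl]ethan-1-one
Product: 22 1-[5-(benzyloxy)-2-methoxyphenyl]ethan-1-one
Conditions: MeI, K2CO3, DMF, 50 °C
Reagents that add atoms: iodomethane, CI
Why: Williamson methylation of the remaining, hydrogen-bonded phenol under slightly forcing conditions; this fixes the methyl ether of ring B.

Step 16
Reactants: 19 4-(benzyloxy)-2-hydroxy-5-{(1R)-3-[4-(benzyloxy)-2-methoxyphenyl]-1-[4-(benzyloxy)phenyl]propyl}benzaldehyde; 22 1-[5-(benzyloxy)-2-methoxyphenyl]ethan-1-one
Product: 23 (2E)-1-[5-(benzyloxy)-2-methoxyphenyl]-3-[4-(benzyloxy)-2-hydroxy-5-{(1R)-3-[4-(benzyloxy)-2-methoxyphenyl]-1-[4-(benzyloxy)phenyl]propyl}phenyl]prop-2-en-1-one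
Conditions: KOH (50% aq), EtOH, rt; then 1 M HCl
Reagents that add atoms: none
Why: Claisen–Schmidt aldol condensation forming C3–C4; dehydration gives the conjugated E-enone, and a chalcone with its phenol on the aldehyde-derived ring cannot close to a flavanone.

Step 17
Reactants: 23 (2E)-1-[5-(benzyloxy)-2-methoxyphenyl]-3-[4-(benzyloxy)-2-hydroxy-5-{(1R)-3-[4-(benzyloxy)-2-methoxyphenyl]-1-[4-(benzyloxy)phenyl]propyl}phenyl]prop-2-en-1-one
Product: 24 1-[5-(benzyloxy)-2-methoxyphenyl]-3-[4-(benzyloxy)-2-hydroxy-5-{(1R)-3-[4-(benzyloxy)-2-methoxyphenyl]-1-[4-(benzyloxy)phenyl]propyl}phenyl]propan-1-one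
Conditions: H2 (1 atm), RhCl(PPh3)3 (5 mol %), toluene/EtOH, 40 °C
Reagents that add atoms: none
Why: Homogeneous hydrogenation of the enone C=C bond; this catalyst does not hydrogenolyse benzyl ethers and leaves the aryl ketone alone.

Step 18
Reactants: 24 1-[5-(benzyloxy)-2-methoxyphenyl]-3-[4-(benzyloxy)-2-hydroxy-5-{(1R)-3-[4-(benzyloxy)-2-methoxyphenyl]-1-[4-(benzyloxy)phenyl]propyl}phenyl]propan-1-one
Product: 25 (1R)-1-[5-(benzyloxy)-2-methoxyphenyl]-3-[4-(benzyloxy)-2-hydroxy-5-{(1R)-3-[4-(benzyloxy)-2-methoxyphenyl]-1-[4-(benzyloxy)phenyl]propyl}phenyl]propan-1-ol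
Conditions: RuCl(p-cymene)[(R,R)-TsDPEN] (2 mol %), HCO2H/Et3N (5:2), DMF, 40 °C
Reagents that add atoms: none
Why: Noyori asymmetric transfer hydrogenation of an aryl alkyl ketone; the (R,R)-catalyst delivers hydride to the face that gives the (R)-carbinol, as with simple aryl alkyl ketones, independently of the remote Cα, and the free phenol is tolerated.

Step 19
Reactants: 25 (1R)-1-[5-(benzyloxy)-2-methoxyphenyl]-3-[4-(benzyloxy)-2-hydroxy-5-{(1R)-3-[4-(benzyloxy)-2-methoxyphenyl]-1-[4-(benzyloxy)phenyl]propyl}phenyl]propan-1-ol
Product: 26 (2S)-7-(benzyloxy)-2-[5-(benzyloxy)-2-methoxyphenyl]-6-{(1R)-3-[4-(benzyloxy)-2-methoxyphenyl]-1-[4-(benzyloxy)phenyl]propyl}-3,4-dihydro-2H-chromene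
Conditions: PPh3, DIAD, THF, 0 °C to rt
Reagents that add atoms: none
Why: Intramolecular Mitsunobu etherification; O1, the only free phenol, displaces the activated carbinol oxygen in a 6-exo-tet closure with inversion, turning the (R)-carbinol into (2S)-C2.

Step 20
Reactants: 26 (2S)-7-(benzyloxy)-2-[5-(benzyloxy)-2-methoxyphenyl]-6-{(1R)-3-[4-(benzyloxy)-2-methoxyphenyl]-1-[4-(benzyloxy)phenyl]propyl}-3,4-dihydro-2H-chromene
Product: 27 (2S)-2-(5-hydroxy-2-methoxyphenyl)-6-[(1R)-3-(4-hydroxy-2-methoxyphenyl)-1-(4-hydroxyphenyl)propyl]-3,4-dihydro-2H-chromen-7-ol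
Conditions: H2 (1 atm), 10% Pd/C, EtOAc/MeOH, rt
Reagents that add atoms: none
Why: Hydrogenolysis of four aryl benzyl ethers under neutral conditions; the methyl ethers are inert and the cyclic C2–O1 ether is cleaved far more slowly than the benzyl ethers, so the reaction is stopped when hydrogen uptake ends.

## Compound list

1 | 4,4'-dihydroxybenzophenone | O=C(c1ccc(O)cc1)c1ccc(O)cc1 | starting material
2 | 4,4'-bis(benzyloxy)benzophenone | O=C(c1ccc(OCc2ccccc2)cc1)c1ccc(OCc2ccccc2)cc1 | intermediate
3 | trimethyl phosphonoacetate | COC(=O)CP(=O)(OC)OC | starting material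
4 | methyl 3,3-bis[4-(benzyloxy)phenyl]prop-2-enoate | COC(=O)C=C(c1ccc(OCc2ccccc2)cc1)c1ccc(OCc2ccccc2)cc1 | intermediate
5 | methyl 3,3-bis[4-(benzyloxy)phenyl]propanoate | COC(=O)CC(c1ccc(OCc2ccccc2)cc1)c1ccc(OCc2ccccc2)cc1 | intermediate
6 | 3,3-bis[4-(benzyloxy)phenyl]propanoic acid | OC(=O)CC(c1ccc(OCc2ccccc2)cc1)c1ccc(OCc2ccccc2)cc1 | intermediate
7 | (4R)-7-(benzyloxy)-4-[4-(benzyloxy)phenyl]-3,4-dihydro-2H-chromen-2-one | O=C1C[C@H](c2ccc(OCc3ccccc3)cc2)c2ccc(OCc3ccccc3)cc2O1 | intermediate
8 | (3R)-3-[4-(benzyloxy)-2-hydroxyphenyl]-3-[4-(benzyloxy)phenyl]-N-methoxy-N-methylpropanamide | CON(C)C(=O)C[C@H](c1ccc(OCc2ccccc2)cc1)c1ccc(OCc2ccccc2)cc1O | intermediate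
9 | (3R)-3-[2,4-bis(benzyloxy)phenyl]-3-[4-(benzyloxy)phenyl]-N-methoxy-N-methylpropanamide | CON(C)C(=O)C[C@H](c1ccc(OCc2ccccc2)cc1)c1ccc(OCc2ccccc2)cc1OCc1ccccc1 | intermediate
10 | (3R)-3-[2,4-bis(benzyloxy)-5-bromophenyl]-3-[4-(benzyloxy)phenyl]-N-methoxy-N-methylpropanamide | CON(C)C(=O)C[C@H](c1ccc(OCc2ccccc2)cc1)c1cc(Br)c(OCc2ccccc2)cc1OCc1ccccc1 | intermediate
11 | 4-bromo-3-methoxyphenol | COc1cc(O)ccc1Br | starting material
12 | 4-(benzyloxy)-1-bromo-2-methoxybenzene | COc1cc(OCc2ccccc2)ccc1Br | intermediate
13 | [4-(benzyloxy)-2-methoxyphenyl]magnesium bromide | COc1cc(OCc2ccccc2)ccc1[Mg]Br | intermediate (not isolated)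
14 | (3R)-1-[4-(benzyloxy)-2-methoxyphenyl]-3-[2,4-bis(benzyloxy)-5-bromophenyl]-3-[4-(benzyloxy)phenyl]propan-1-one | COc1cc(OCc2ccccc2)ccc1C(=O)C[C@H](c1ccc(OCc2ccccc2)cc1)c1cc(Br)c(OCc2ccccc2)cc1OCc1ccccc1 | intermediate
15 | (3R)-1-[4-(benzyloxy)-2-methoxyphenyl]-3-[2,4-bis(benzyloxy)-5-bromophenyl]-3-[4-(benzyloxy)phenyl]propan-1-ol, both epimers at C1 | COc1cc(OCc2ccccc2)ccc1C(O)C[C@H](c1ccc(OCc2ccccc2)cc1)c1cc(Br)c(OCc2ccccc2)cc1OCc1ccccc1 | intermediate (not isolated)
16 | 1,5-bis(benzyloxy)-2-bromo-4-{(1R)-3-[4-(benzyloxy)-2-methoxyphenyl]-1-[4-(benzyloxy)phenyl]propyl}benzene | COc1cc(OCc2ccccc2)ccc1CC[C@H](c1ccc(OCc2ccccc2)cc1)c1cc(Br)c(OCc2ccccc2)cc1OCc1ccccc1 | intermediate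
17 | (2,4-bis(benzyloxy)-5-{(1R)-3-[4-(benzyloxy)-2-methoxyphenyl]-1-[4-(benzyloxy)phenyl]propyl}phenyl)lithium | COc1cc(OCc2ccccc2)ccc1CC[C@H](c1ccc(OCc2ccccc2)cc1)c1cc([Li])c(OCc2ccccc2)cc1OCc1ccccc1 | intermediate (not isolated)
18 | 2,4-bis(benzyloxy)-5-{(1R)-3-[4-(benzyloxy)-2-methoxyphenyl]-1-[4-(benzyloxy)phenyl]propyl}benzaldehyde | COc1cc(OCc2ccccc2)ccc1CC[C@H](c1ccc(OCc2ccccc2)cc1)c1cc(C=O)c(OCc2ccccc2)cc1OCc1ccccc1 | intermediate
19 | 4-(benzyloxy)-2-hydroxy-5-{(1R)-3-[4-(benzyloxy)-2-methoxyphenyl]-1-[4-(benzyloxy)phenyl]propyl}benzaldehyde | COc1cc(OCc2ccccc2)ccc1CC[C@H](c1ccc(OCc2ccccc2)cc1)c1cc(C=O)c(O)cc1OCc1ccccc1 | intermediate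
20 | 2',5'-dihydroxyacetophenone | CC(=O)c1cc(O)ccc1O | starting material
21 | 1-[5-(benzyloxy)-2-hydroxyphenyl]ethan-1-one | CC(=O)c1cc(OCc2ccccc2)ccc1O | intermediate
22 | 1-[5-(benzyloxy)-2-methoxyphenyl]ethan-1-one | COc1ccc(OCc2ccccc2)cc1C(C)=O | intermediate
23 | (2E)-1-[5-(benzyloxy)-2-methoxyphenyl]-3-[4-(benzyloxy)-2-hydroxy-5-{(1R)-3-[4-(benzyloxy)-2-methoxyphenyl]-1-[4-(benzyloxy)phenyl]propyl}phenyl]prop-2-en-1-one | COc1cc(OCc2ccccc2)ccc1CC[C@H](c1ccc(OCc2ccccc2)cc1)c1cc(/C=C/C(=O)c2cc(OCc3ccccc3)ccc2OC)c(O)cc1OCc1ccccc1 | intermediate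
24 | 1-[5-(benzyloxy)-2-methoxyphenyl]-3-[4-(benzyloxy)-2-hydroxy-5-{(1R)-3-[4-(benzyloxy)-2-methoxyphenyl]-1-[4-(benzyloxy)phenyl]propyl}phenyl]propan-1-one | COc1cc(OCc2ccccc2)ccc1CC[C@H](c1ccc(OCc2ccccc2)cc1)c1cc(CCC(=O)c2cc(OCc3ccccc3)ccc2OC)c(O)cc1OCc1ccccc1 | intermediate
25 | (1R)-1-[5-(benzyloxy)-2-methoxyphenyl]-3-[4-(benzyloxy)-2-hydroxy-5-{(1R)-3-[4-(benzyloxy)-2-methoxyphenyl]-1-[4-(benzyloxy)phenyl]propyl}phenyl]propan-1-ol | COc1cc(OCc2ccccc2)ccc1CC[C@H](c1ccc(OCc2ccccc2)cc1)c1cc(CC[C@@H](O)c2cc(OCc3ccccc3)ccc2OC)c(O)cc1OCc1ccccc1 | intermediate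
26 | (2S)-7-(benzyloxy)-2-[5-(benzyloxy)-2-methoxyphenyl]-6-{(1R)-3-[4-(benzyloxy)-2-methoxyphenyl]-1-[4-(benzyloxy)phenyl]propyl}-3,4-dihydro-2H-chromene | COc1cc(OCc2ccccc2)ccc1CC[C@H](c1ccc(OCc2ccccc2)cc1)c1cc2c(cc1OCc1ccccc1)O[C@H](c1cc(OCc3ccccc3)ccc1OC)CC2 | intermediate
27 | (2S)-2-(5-hydroxy-2-methoxyphenyl)-6-[(1R)-3-(4-hydroxy-2-methoxyphenyl)-1-(4-hydroxyphenyl)propyl]-3,4-dihydro-2H-chromen-7-ol | COc1cc(O)ccc1CC[C@H](c1ccc(O)cc1)c1cc2c(cc1O)O[C@H](c1cc(O)ccc1OC)CC2 | target

## Step count and least certain steps

Total: 20 steps. Longest linear sequence: 17 steps (steps 1 to 8, 10 to 13 and 16 to 20). Step 9 and steps 14 and 15 are side branches.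

**Step 5 (key step).** Two processes are most likely to spoil it. One is poor discrimination between the two enantiotopic rings in a seven-membered, more flexible palladacycle. The other is loss of turnover, if metalation through the larger ring is slower than direct oxidation of the benzyloxyarenes by the iodine oxidant. The fallback uses known chemistry and sets Cα by facial selection on an alkene instead of ring selection. It sets out from 3. Horner–Wadsworth–Emmons reaction of 3 with commercial 2,4-bis(benzyloxy)benzaldehyde F1 gives methyl (2E)-3-[2,4-bis(benzyloxy)phenyl]prop-2-enoate F2. Asymmetric 1,4-addition of [4-(benzyloxy)phenyl]boronic acid F3, catalysed by [RhCl(C2H4)2]2 with a chiral diene ligand and aqueous KOH in dioxane, gives methyl (3R)-3-[2,4-bis(benzyloxy)phenyl]-3-[4-(benzyloxy)phenyl]propanoate F4. Treatment of F4 with Me(MeO)NH·HCl and i-PrMgCl gives the Weinreb amide, and the fallback comes back to the route at 9.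

**Step 11.** The benzylic cation may be diverted, either by cyclisation onto a neighbouring aryl ring (indane formation) or by acid-induced loss or migration of benzyl groups during prolonged exposure to TFA. The fallback avoids the cation. It sets out from 14, which is condensed with tosylhydrazine to the tosylhydrazone F5. Reduction of F5 with catecholborane followed by NaOAc·3H2O expels sulfinate and nitrogen from the diazene. It comes back at 16.

**Step 13.** Selectivity among the benzyl ethers may be incomplete, with partial loss of the O7 benzyl group or stalled cleavage. The fallback gives up the single free phenol and relies on ring size. It sets out from 18, which is condensed with 22 (KOH, EtOH) to the fully benzylated chalcone F6. Hydrogenation of F6 (H2, 10% Pd/C, EtOAc) removes all five benzyl groups and saturates the alkene to give the pentaphenol ketone F7. Transfer hydrogenation of F7 as in step 18 gives the (1R)-carbinol F8. Mitsunobu closure of F8 at high dilution, where only O1 can reach C2 through a six-membered transition state, comes back at 27.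

**Step 19.** The activated ortho-methoxybenzylic oxyphosphonium ion may ionise partly, which would erode the C2 configuration or cause elimination to a styrene. The fallback sets C2 by hydrogenation instead of inversion. It sets out from 24, which is cyclodehydrated (p-TsOH, toluene, reflux) to the 2-aryl-4H-chromene F9. Asymmetric hydrogenation of the enol ether double bond of F9 with an iridium complex [Ir(cod)(L)]BArF, where L is a chiral phosphine–oxazoline ligand, comes back at 26.

**Step 2.** Olefination of the hindered, electron-rich diaryl ketone may be slow and incomplete. The fallback sets out from 2. A Reformatsky reaction with methyl bromoacetate and Zn dust gives methyl 3,3-bis[4-(benzyloxy)phenyl]-3-hydroxypropanoate F10. The doubly benzylic hydroxyl of F10 is removed by Et3SiH and TFA in CH2Cl2 at 0 °C, and the fallback comes back at 5.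

## Further compounds

F1 | step 5 | 2,4-bis(benzyloxy)benzaldehyde | O=Cc1ccc(OCc2ccccc2)cc1OCc1ccccc1
F2 | step 5 | methyl (2E)-3-[2,4-bis(benzyloxy)phenyl]prop-2-enoate | COC(=O)/C=C/c1ccc(OCc2ccccc2)cc1OCc1ccccc1
F3 | step 5 | [4-(benzyloxy)phenyl]boronic acid | OB(O)c1ccc(OCc2ccccc2)cc1
F4 | step 5 | methyl (3R)-3-[2,4-bis(benzyloxy)phenyl]-3-[4-(benzyloxy)phenyl]propanoate | COC(=O)C[C@H](c1ccc(OCc2ccccc2)cc1)c1ccc(OCc2ccccc2)cc1OCc1ccccc1
F5 | step 11 | tosylhydrazone of ketone 14 | COc1cc(OCc2ccccc2)ccc1C(=NNS(=O)(=O)c1ccc(C)cc1)C[C@H](c1ccc(OCc2ccccc2)cc1)c1cc(Br)c(OCc2ccccc2)cc1OCc1ccccc1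
F6 | step 13 | (2E)-1-[5-(benzyloxy)-2-methoxyphenyl]-3-[2,4-bis(benzyloxy)-5-{(1R)-3-[4-(benzyloxy)-2-methoxyphenyl]-1-[4-(benzyloxy)phenyl]propyl}phenyl]prop-2-en-1-one | COc1cc(OCc2ccccc2)ccc1CC[C@H](c1ccc(OCc2ccccc2)cc1)c1cc(/C=C/C(=O)c2cc(OCc3ccccc3)ccc2OC)c(OCc2ccccc2)cc1OCc1ccccc1
F7 | step 13 | 3-{2,4-dihydroxy-5-[(1R)-3-(4-hydroxy-2-methoxyphenyl)-1-(4-hydroxyphenyl)propyl]phenyl}-1-(5-hydroxy-2-methoxyphenyl)propan-1-one | COc1cc(O)ccc1CC[C@H](c1ccc(O)cc1)c1cc(CCC(=O)c2cc(O)ccc2OC)c(O)cc1O
F8 | step 13 | 4-[(3R)-3-hydroxy-3-(5-hydroxy-2-methoxyphenyl)propyl]-6-[(1R)-3-(4-hydroxy-2-methoxyphenyl)-1-(4-hydroxyphenyl)propyl]benzene-1,3-diol | COc1cc(O)ccc1CC[C@H](c1ccc(O)cc1)c1cc(CC[C@@H](O)c2cc(O)ccc2OC)c(O)cc1O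
F9 | step 19 | 7-(benzyloxy)-2-[5-(benzyloxy)-2-methoxyphenyl]-6-{(1R)-3-[4-(benzyloxy)-2-methoxyphenyl]-1-[4-(benzyloxy)phenyl]propyl}-4H-chromene | COc1cc(OCc2ccccc2)ccc1CC[C@H](c1ccc(OCc2ccccc2)cc1)c1cc2c(cc1OCc1ccccc1)OC(c1cc(OCc3ccccc3)ccc1OC)=CC2
F10 | step 2 | methyl 3,3-bis[4-(benzyloxy)phenyl]-3-hydroxypropanoate | COC(=O)CC(O)(c1ccc(OCc2ccccc2)cc1)c1ccc(OCc2ccccc2)cc1
A1 | alternative 1 | tribenzyl ether of the target with free C7 phenol | COc1cc(OCc2ccccc2)ccc1CC[C@H](c1ccc(OCc2ccccc2)cc1)c1cc2c(cc1O)O[C@H](c1cc(OCc3ccccc3)ccc1OC)CC2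
A2 | alternative 1 | open-chain diazo enone with tethered ethynyl ether | COc1cc(OCc2ccccc2)ccc1CC[C@H](c1ccc(OCc2ccccc2)cc1)/C=C/C(=O)C(=[N+]=[N-])CC[C@@H](c1cc(OCc2ccccc2)ccc1OC)OC#C
A3 | alternative 2 | tetrabenzyl flav-3-ene | COc1cc(OCc2ccccc2)ccc1CC[C@H](c1ccc(OCc2ccccc2)cc1)c1cc2c(cc1OCc1ccccc1)O[C@H](c1cc(OCc3ccccc3)ccc1OC)C=C2
A4 | alternative 2 | O1 aryl propargyl ether with C2 in place | COc1cc(OCc2ccccc2)ccc1CC[C@H](c1ccc(OCc2ccccc2)cc1)c1ccc(O[C@H](c2cc(OCc3ccccc3)ccc2OC)C#C)cc1OCc1ccccc1
A5 | alternative 3 | linear bis-pyran with a cis-2,4-diarylchroman unit | COc1cc(O)ccc1[C@@H]2C[C@H](c1ccc(OCc5ccccc5)cc1)c3cc4c(cc3O2)O[C@H](c1cc(OCc5ccccc5)ccc1OC)CC4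
A6 | alternative 3 | C6 ortho-hydroxybenzhydrol of the preformed flavan | OC(c1ccc(OCc2ccccc2)cc1)c1cc2c(cc1O)O[C@H](c1cc(OCc3ccccc3)ccc1OC)CC2
A7 | alternative 3 | 3-methoxy-4-vinylphenol | COc1cc(O)ccc1C=C
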